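At early times the charged D leaves by two roads, dissolving and pairing, and the ledger below follows how they share it.

    D ⇌ X, rate k1*(cs1 - [X]) while solid is left; crystals form when [X] > cs1 (cs1 = 19 mM, k1 = 0.0034 s⁻¹)
    X + E → X.E (k2 = 1.4 M⁻¹ s⁻¹)
    X + X.E → X.X.E (k3 = 0.16 M⁻¹ s⁻¹)
    J ⇌ E, rate k4*(csat - [E]) (k4 = 0.24 s⁻¹, csat = 12 mM)
    2 D → D2 (k5 = 0.14 M⁻¹ s⁻¹)
    G ⇌ X.E, rate k6*(cs6 - [X.E]) while solid is left; crystals form when [X.E] > cs6 (cs6 = 24 mM, k6 = 0.030 s⁻¹)
D 0.050 M; J 12 mM (held); time 40 min
- percentages count the D that a species holds: one X.X.E or D2 counts as two
- X.E is meant together with its G
- two of one species on the left: rate k times its square, two consumed each time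
- solid, in amounts per volume of the solution: D, G
- at the start none of E is dissolved
- at the start none of D is in solution
- X means what is dissolved; the solid is not counted in it
- run time (flask): 40 min
* the X.E and G together standing at 40 min, as a percentage of the D charged
* concentration of X in solution at 40 min, in percent of saturation

You can keep the ledger of D, the limiting reagent, by hand. While X stays low, dissolving spends D at a steady rate, zero order in D:

dissolving = 3.88 mM min⁻¹

Pairing is second order, so the concentration of D sets its rate. Setting the two rates equal gives

15.2 mM

This is the crossover concentration, the amount of D at which dissolving and pairing spend it equally. Your charge of 0.050 M stands above it, so pairing leads at first.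

Integrating both roads together, the D that dissolves is the crossover times an arctangent. For a charge well above the crossover, that arctangent is close to a right angle in radians less crossover/charge. I round the right angle down a little, to allow for the X standing in solution:

first entry, dissolved = 15.2 mM × (1.50 − 0.304) = 18.2 mM, or 36.4 % of the charge

second entry, paired into D2: the other 63.6 %

Next, the dissolved X meets E, which is refilled faster than X consumes it, so you may hold E at saturation. X also lands on X.E, and to first order this gives

third entry, X.E = dissolved × (1 − dissolved × 9.52 M⁻¹) = 15.0 mM

That is below the solubility of X.E, so no G enters the ledger, and my y is 30.1 %. At the steady rate that amount takes 4.69 min, which is my estimate of when dissolving ends. Against E, X has a half-life of 0.688 min, so my sat, taking X from saturation over the remaining time, is <0.001 %.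

The forecast gave 31 % and 0 %, holding that “The dimerisation of D far outruns dissolution”. Its y stands slightly above mine.

The simulation gives 31.5 % and 0 %, so the forecast stands within its margins.

This flask has come to rest: by 6.49 min D, solid and dissolved, is below 2 % of its charge, and at 20.0 min X.E and G together stand at 31.5 %, beside 63.1 % in D2 and 5.36 % in X.X.E. In the neighbour flask charged with 0.12 M of D, further above the crossover, the same ledger gives 20.9 mM dissolved and 13.9 % of its charge as X.E, and that flask holds 14.5 % of its charge as X.E and G together. Left on to 400 min, the flask charged with 0.050 M of D shows no change in the answer y: it still holds 31.5 % of X.E and G together.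

All constants come from no measurement; the result is computed.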